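**Retrosynthetic overview**
1. The last bond made is C6–C7. The C6(O)–C7–C11(=C13H2)–C12(=O)–O array of the α-methylene-γ-butyrolactone (ring O/C6/C7/C11/C12) is the retron of an SE2′ addition of a C13-metalated 2-(methoxycarbonyl)allyl unit (C11=C7) to a C6 aldehyde. Run intramolecularly on an acyclic bromo-aldehyde, it closes the cyclodecadiene (C1–C10) and, by lactonisation onto C12, the lactone, and sets C6 and C7. The Z-C4=C5 / cis-2,3-oxirane / C1=C10 segment is a rigid hairpin that holds C6 next to C7.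
2. The seco chain, with all four esters and the oxirane in place, is cut at C9–C10 into a West (Z)-α-iodoenoate (C14, C10, C1–C6) and an East C9 aldehyde (C7–C9, C11–C13, C8 ester), joined by Ni/Cr alkenylation.
3. West: but-2-yn-1-ol → Z-iodoalkene → Sonogashira → cis-semireduction → asymmetric epoxidation (C2, C3) → iodo-Wittig.
4. East: (R)-solketal (C8) → 2-O-acyl glyceraldehyde carrying the side-chain acid (from benzyl tiglate by asymmetric epoxidation and acetolysis) → vinylalumination (Baylis–Hillman alcohol as latent allyl bromide).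
5. Ring order: oxirane first (step 5); carbocycle and lactone together in the last step.

Key step: step 26

Remark: germacrane-type locants are used throughout (ring C1–C10, lactone O on C6, C11/C12/C13 = lactone α-carbon, C=O and exocyclic CH2, C14 = ester carbon on C10, C15 = CH3 on C4); R*CO = (2S,3S)-3-acetoxy-2-methyl-2-(triethylsilyloxy)butanoyl and RCO = its free tertiary alcohol; the C7 carbinol of 26–33 becomes sp2 in step 25, so these are taken as C7-epimer mixtures and written without a descriptor there; the numbered starting materials are assumed to be commercial.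

**Step 1**
Reactants: 1 but-2-yn-1-ol
Product: 3 (2Z)-3-iodobut-2-en-1-ol, via cyclic alkenylalanate 2 (not isolated)
Conditions: Red-Al, THF, 0 °C → rt; then I2, THF, −78 → 0 °C
Reagents that add atoms: iodine, II
Why: Hydroxyl-directed trans-hydroalumination of the propargylic alcohol puts Al on the distal carbon inside the five-membered alanate 2, and iodinolysis with retention gives the Z-iodoalkene (I cis to CH2OH), which fixes the later C4=C5 geometry.

**Step 2**
Reactants: 3 (2Z)-3-iodobut-2-en-1-ol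
Product: 4 tert-butyl{[(2Z)-3-iodobut-2-en-1-yl]oxy}dimethylsilane
Conditions: TBSCl, imidazole, DMF, 0 °C → rt
Reagents that add atoms: tert-butyldimethylsilyl chloride, CC(C)(C)[Si](C)(C)Cl
Why: Imidazole-mediated silylation of the primary allylic alcohol; no stereocentre is involved.

**Step 3**
Reactants: 4 tert-butyl{[(2Z)-3-iodobut-2-en-1-yl]oxy}dimethylsilane; 5 prop-2-yn-1-ol
Product: 6 (4Z)-6-[(tert-butyldimethylsilyl)oxy]-4-methylhex-4-en-2-yn-1-ol
Conditions: Pd(PPh3)2Cl2 (3 mol %), CuI (5 mol %), Et3N, THF, rt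
Reagents that add atoms: none
Why: Sonogashira coupling of the alkenyl iodide with the terminal alkyne forms C3–C4 with retention of the alkene geometry and tolerates the free propargylic alcohol.

**Step 4**
Reactants: 6 (4Z)-6-[(tert-butyldimethylsilyl)oxy]-4-methylhex-4-en-2-yn-1-ol
Product: 7 (2Z,4Z)-6-[(tert-butyldimethylsilyl)oxy]-4-methylhexa-2,4-dien-1-ol
Conditions: Zn(Cu/Ag), MeOH–H2O, 40 °C
Reagents that add atoms: none
Why: Activated zinc reduces only the conjugated triple bond by syn delivery of two hydrogens (cis-selective semireduction of an enyne), giving the 2Z alkene without over-reduction or isomerisation of C4=C5.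

**Step 5**
Reactants: 7 (2Z,4Z)-6-[(tert-butyldimethylsilyl)oxy]-4-methylhexa-2,4-dien-1-ol
Product: 8 [(2R,3S)-3-{(2Z)-4-[(tert-butyldimethylsilyl)oxy]but-2-en-2-yl}oxiran-2-yl]methanol
Conditions: Ti(OiPr)4 (20 mol %), D-(−)-diethyl tartrate (24 mol %), t-BuOOH, 4 Å MS, CH2Cl2, −20 °C
Reagents that add atoms: tert-butyl hydroperoxide, CC(C)(C)OO
Why: Sharpless asymmetric epoxidation is directed by the free allylic hydroxyl to C2=C3 only, is stereospecific (Z-alkene gives the cis-oxirane), and with D-(−)-tartrate should deliver oxygen to the face that gives the (2R,3S) epoxide.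

**Step 6**
Reactants: 8 [(2R,3S)-3-{(2Z)-4-[(tert-butyldimethylsilyl)oxy]but-2-en-2-yl}oxiran-2-yl]methanol
Product: 9 (2S,3S)-3-{(2Z)-4-[(tert-butyldimethylsilyl)oxy]but-2-en-2-yl}oxirane-2-carbaldehyde
Conditions: Dess–Martin periodinane, NaHCO3, CH2Cl2, 0 °C
Reagents that add atoms: none
Why: Dess–Martin oxidation under buffered, non-basic conditions should give the cis-epoxy aldehyde without epimerisation at C2 or opening of the vinyl oxirane (the descriptor at C2 changes only by priority).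

**Step 7**
Reactants: 9 (2S,3S)-3-{(2Z)-4-[(tert-butyldimethylsilyl)oxy]but-2-en-2-yl}oxirane-2-carbaldehyde; 10 methyl (triphenyl-λ5-phosphanylidene)acetate
Product: 12 methyl (2Z)-3-[(2R,3S)-3-{(2Z)-4-[(tert-butyldimethylsilyl)oxy]but-2-en-2-yl}oxiran-2-yl]-2-iodoprop-2-enoate, via iodo ylide 11 (not isolated)
Conditions: 10, N-iodosuccinimide, CH2Cl2, −20 °C; then 9, 0 °C → rt
Reagents that add atoms: N-iodosuccinimide, O=C1CCC(=O)N1I
Why: Iodination of the stabilised ylide gives the α-iodo ylide 11, whose Wittig olefination of the aldehyde under neutral conditions should give the (Z)-α-iodoenoate (ester trans to C2), the usual selectivity of α-halo stabilised ylides.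

**Step 8**
Reactants: 13 benzyl (2E)-2-methylbut-2-enoate (benzyl tiglate)
Product: 14 benzyl (2S,3R)-2,3-dimethyloxirane-2-carboxylate
Conditions: D-fructose-derived Shi ketone (acetate-modified, 25 mol %), Oxone, NaHCO3, Bu4NHSO4 (cat.), MeCN–aq. Na2EDTA, 0 °C
Reagents that add atoms: potassium peroxymonosulfate (Oxone), [K+].[O-]S(=O)(=O)OO
Why: Shi epoxidation (chiral dioxirane, spiro transition state) of the trisubstituted E-enoate is stereospecific for the alkene geometry and should give the (2S,3R) glycidic ester, the facial sense this ketone shows with E-enoates.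

**Step 9**
Reactants: 14 benzyl (2S,3R)-2,3-dimethyloxirane-2-carboxylate
Product: 15 benzyl (2S,3S)-3-acetoxy-2-hydroxy-2-methylbutanoate
Conditions: AcOH, Sc(OTf)3 (5 mol %), rt → 40 °C
Reagents that add atoms: acetic acid, CC(=O)O
Why: Acid-catalysed epoxide opening by acetic acid occurs by SN2 with inversion at C3, the carbon remote from the ester (C2 is tertiary and deactivated by the carbonyl), so C3 becomes S while the C2–O bond and its configuration are kept.

**Step 10**
Reactants: 15 benzyl (2S,3S)-3-acetoxy-2-hydroxy-2-methylbutanoate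
Product: 16 benzyl (2S,3S)-3-acetoxy-2-methyl-2-[(triethylsilyl)oxy]butanoate
Conditions: TESOTf, 2,6-lutidine, CH2Cl2, 0 °C → rt
Reagents that add atoms: triethylsilyl triflate, CC[Si](CC)(CC)OS(=O)(=O)C(F)(F)F
Why: Silyl triflate silylation protects the hindered tertiary alcohol so that the acid can be activated without self-acylation; the group leaves later with the other silyl ethers.

**Step 11**
Reactants: 16 benzyl (2S,3S)-3-acetoxy-2-methyl-2-[(triethylsilyl)oxy]butanoate
Product: 17 (2S,3S)-3-acetoxy-2-methyl-2-[(triethylsilyl)oxy]butanoic acid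
Conditions: H2 (1 atm), 10 % Pd/C, EtOAc, rt
Reagents that add atoms: none
Why: Hydrogenolysis of the benzyl ester frees the acid under neutral conditions that leave the acetate and the silyl ether untouched.

**Step 12**
Reactants: 18 [(4R)-2,2-dimethyl-1,3-dioxolan-4-yl]methanol ((R)-solketal)
Product: 19 (4R)-4-{[(4-methoxybenzyl)oxy]methyl}-2,2-dimethyl-1,3-dioxolane
Conditions: NaH, PMBCl, Bu4NI (cat.), THF–DMF, 0 °C → rt
Reagents that add atoms: 4-methoxybenzyl chloride, COc1ccc(CCl)cc1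
Why: Williamson etherification of the alkoxide; the stereocentre (future C8) is not touched.

**Step 13**
Reactants: 19 (4R)-4-{[(4-methoxybenzyl)oxy]methyl}-2,2-dimethyl-1,3-dioxolane
Product: 20 (2S)-3-[(4-methoxybenzyl)oxy]propane-1,2-diol
Conditions: AcOH–H2O (4:1), 40 °C
Reagents that add atoms: none
Why: Acid hydrolysis of the isopropylidene acetal; the PMB ether survives and the descriptor changes only by priority.

**Step 14**
Reactants: 20 (2S)-3-[(4-methoxybenzyl)oxy]propane-1,2-diol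
Product: 21 (2R)-1-[(4-methoxybenzyl)oxy]-3-[(triethylsilyl)oxy]propan-2-ol
Conditions: TESCl (1.05 equiv), imidazole, CH2Cl2, −78 → −40 °C
Reagents that add atoms: triethylsilyl chloride, CC[Si](Cl)(CC)CC
Why: Kinetically selective silylation of the primary over the secondary hydroxyl at low temperature.

**Step 15**
Reactants: 21 (2R)-1-[(4-methoxybenzyl)oxy]-3-[(triethylsilyl)oxy]propan-2-ol; 17 (2S,3S)-3-acetoxy-2-methyl-2-[(triethylsilyl)oxy]butanoic acid
Product: 22 (2R)-1-[(4-methoxybenzyl)oxy]-3-[(triethylsilyl)oxy]propan-2-yl (2S,3S)-3-acetoxy-2-methyl-2-[(triethylsilyl)oxy]butanoate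
Conditions: 17, 2,4,6-trichlorobenzoyl chloride, Et3N, toluene, rt; then 21, DMAP, rt → 40 °C
Reagents that add atoms: none
Why: Yamaguchi esterification (mixed anhydride, DMAP acyl transfer) couples the hindered acid with an unhindered secondary alcohol, and it is done before any ester is present that a free C8 hydroxyl could lactonise onto.

**Step 16**
Reactants: 22 (2R)-1-[(4-methoxybenzyl)oxy]-3-[(triethylsilyl)oxy]propan-2-yl (2S,3S)-3-acetoxy-2-methyl-2-[(triethylsilyl)oxy]butanoate
Product: 23 (2R)-1-[(4-methoxybenzyl)oxy]-3-oxopropan-2-yl (2S,3S)-3-acetoxy-2-methyl-2-[(triethylsilyl)oxy]butanoate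
Conditions: (COCl)2, DMSO, CH2Cl2, −78 → −35 °C; then Et3N, −78 → 0 °C
Reagents that add atoms: none
Why: Swern conditions oxidise a primary triethylsilyl ether directly to the aldehyde (silyl transfer to the chlorosulfonium, then ylide fragmentation), which spares the tertiary silyl ether and the PMB ether and avoids a free hydroxyl next to the ester.

**Step 17**
Reactants: 23 (2R)-1-[(4-methoxybenzyl)oxy]-3-oxopropan-2-yl (2S,3S)-3-acetoxy-2-methyl-2-[(triethylsilyl)oxy]butanoate; 24 methyl prop-2-ynoate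
Product: 26 methyl (4R)-3-hydroxy-5-[(4-methoxybenzyl)oxy]-2-methylidene-4-(R*CO-oxy)pentanoate (C3 = C7 epimers), via vinylalane 25 (not isolated)
Conditions: 24, DIBAL-H, NMO, THF, 0 °C; then 23, −78 → 0 °C; Rochelle salt work-up
Reagents that add atoms: none
Why: Hydroalumination of the propiolate gives the α-aluminated acrylate 25, which adds to the aldehyde (vinylalumination) to give the Morita–Baylis–Hillman-type adduct without amine base, so the α-acyloxy aldehyde should not epimerise; the new C7 carbinol is stereochemically irrelevant.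

**Step 18**
Reactants: 26 methyl (4R)-3-hydroxy-5-[(4-methoxybenzyl)oxy]-2-methylidene-4-(R*CO-oxy)pentanoate
Product: 27 methyl (4R)-3-[(tert-butyldimethylsilyl)oxy]-5-[(4-methoxybenzyl)oxy]-2-methylidene-4-(R*CO-oxy)pentanoate
Conditions: TBSOTf, 2,6-lutidine, CH2Cl2, −78 → 0 °C
Reagents that add atoms: tert-butyldimethylsilyl triflate, CC(C)(C)[Si](C)(C)OS(=O)(=O)C(F)(F)F
Why: Silyl triflate silylation blocks the C7 hydroxyl (and acyl migration from O8) during the following steps.

**Step 19**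
Reactants: 27 methyl (4R)-3-[(tert-butyldimethylsilyl)oxy]-5-[(4-methoxybenzyl)oxy]-2-methylidene-4-(R*CO-oxy)pentanoate
Product: 28 methyl (4R)-3-[(tert-butyldimethylsilyl)oxy]-5-hydroxy-2-methylidene-4-(R*CO-oxy)pentanoate
Conditions: DDQ, CH2Cl2–pH 7 buffer, 0 °C
Reagents that add atoms: none
Why: Oxidative PMB cleavage by DDQ (benzylic oxocarbenium, then hydrolysis) under neutral conditions leaves the silyl ethers, esters and acrylate alone; 28 is used at once to forestall acyl migration to the primary hydroxyl.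

**Step 20**
Reactants: 28 methyl (4R)-3-[(tert-butyldimethylsilyl)oxy]-5-hydroxy-2-methylidene-4-(R*CO-oxy)pentanoate
Product: 29 methyl (4S)-3-[(tert-butyldimethylsilyl)oxy]-2-methylidene-5-oxo-4-(R*CO-oxy)pentanoate
Conditions: Dess–Martin periodinane, NaHCO3, CH2Cl2, 0 °C → rt
Reagents that add atoms: none
Why: Dess–Martin oxidation gives the α-acyloxy aldehyde (C9) under neutral conditions without epimerising C8 (descriptor change by priority only).

**Step 21**
Reactants: 29 methyl (4S)-3-[(tert-butyldimethylsilyl)oxy]-2-methylidene-5-oxo-4-(R*CO-oxy)pentanoate; 12 methyl (2Z)-3-[(2R,3S)-3-{(2Z)-4-[(tert-butyldimethylsilyl)oxy]but-2-en-2-yl}oxiran-2-yl]-2-iodoprop-2-enoate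
Product: 30 seco C9 alcohol, C13H2=C11(CO2Me)–C7H(OTBS)–C8H(OCOR*)–C9H(OH)–C10(CO2Me)=C1H–[C2,C3 cis-oxirane]–C4(CH3)=C5H–C6H2OTBS (8R,9S,2R,3S; 1(10)E,4Z)
Conditions: CrCl2 (20 mol %), chiral sulfonamide–oxazoline ligand (22 mol %), proton sponge (22 mol %), NiCl2·(2,9-dimethylphenanthroline) (2 mol %), Mn, Cp2ZrCl2, LiCl, MeCN, rt
Reagents that add atoms: none
Why: In this asymmetric Nozaki–Hiyama–Kishi alkenylation Ni(0) inserts into the C10–I bond with retention, transmetalation gives the alkenylchromium(III), which adds to the aldehyde only (esters, acrylate and oxirane are inert), and the ligated chromium is intended to deliver C10 to the Si face of C9 (9S) against the Felkin–Anh preference of the α-acyloxy aldehyde, the alkoxide being trapped on zirconium so that it cannot lactonise.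

**Step 22**
Reactants: 30 seco C9 alcohol
Product: 31 seco C9 tiglate (as 30 with C9–O–CO–C(CH3)=CH–CH3, E)
Conditions: tiglic acid, 2,4,6-trichlorobenzoyl chloride, Et3N, toluene, rt; then 30, DMAP, rt
Reagents that add atoms: tiglic acid, C/C=C(\C)C(=O)O
Why: Yamaguchi esterification acylates the hindered secondary allylic C9 hydroxyl at oxygen (configuration retained) without the amine-induced deconjugation that the acid chloride can suffer.

**Step 23**
Reactants: 31 seco C9 tiglate
Product: 32 seco triol (C6–OH, C7–OH and the tertiary side-chain OH free; C8–OCOR, C9–OTig)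
Conditions: HF·pyridine, pyridine, THF, 0 °C → rt
Reagents that add atoms: none
Why: Buffered HF·pyridine cleaves the two TBS ethers and the tertiary TES ether in one operation (Si–F bond formation) under weakly acidic conditions that suppress acyl migration and should spare the oxirane.

**Step 24**
Reactants: 32 seco triol
Product: 33 seco enal (C6 aldehyde, 4Z retained; C7–OH free)
Conditions: TEMPO (10 mol %), PhI(OAc)2, CH2Cl2, rt
Reagents that add atoms: none
Why: The oxoammonium (TEMPO/PhI(OAc)2) oxidation is selective for the primary allylic alcohol over the secondary and tertiary hydroxyls and does not isomerise Z-enals.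

**Step 25**
Reactants: 33 seco enal
Product: 34 seco bromo-aldehyde, BrC13H2–C11(CO2Me)=C7H–C8H(OCOR)–C9H(OTig)–C10(CO2Me)=C1H–[C2,C3 cis-oxirane]–C4(CH3)=C5H–C6HO (7Z)
Conditions: NBS, Me2S, CH2Cl2, −20 → 0 °C
Reagents that add atoms: N-bromosuccinimide, O=C1CCC(=O)N1Br
Why: The Corey–Kim-type sulfonium reagent activates the Baylis–Hillman hydroxyl and bromide displaces it by SN2′ to give the rearranged primary allylic bromide as the Z isomer (C8 trans to the ester), which removes the C7 stereocentre so that both epimers converge.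

**Step 26**
Reactants: 34 seco bromo-aldehyde
Product: 37 CNP0202690.1, via allylchromium species 35 (not isolated), via seco hydroxy ester 36 (not isolated)
Conditions: CrCl2 (10 equiv), THF–DMF (4:1), slow addition of 34 to 2 mM, rt; aq. NH4Cl work-up
Reagents that add atoms: none
Why: Two equivalents of CrCl2 reduce the allylic bromide to the 2-(methoxycarbonyl)allylchromium(III) 35 (Cr on C13), which adds through its γ-carbon C7 to the C6 aldehyde (SE2′, 1,2-addition) to give the chromium alkoxide of 36, whose C6–O then acylates the C12 methyl ester. The closest known reaction type is the intramolecular Nozaki–Hiyama–Kishi (Barbier-type) allylation–lactonisation of ω-formyl 2-(bromomethyl)alk-2-enoates used to close ten-membered germacranolide rings. The carbocycle closes by 10-exo-trig attack on C6=O (C11=C13 becoming exocyclic) and the lactone by 5-exo-trig acyl substitution at C12. C6 is set by the Z-allylchromium (C8 cis to CH2Cr, held there by the ester) reacting through a closed chair transition state with C8 axial, which gives the syn adduct and hence the cis-fused lactone (6R); C7 is set by C8, because A(1,3) strain with CH2Cr puts H-8 in the alkene plane and the tether through C9 brings the aldehyde to the face opposite the C8 acyloxy group (7R). The step needs ring closure to beat oligomerisation and 1,4-elimination of the C8 carboxylate from 35 (high dilution and the hairpin of the C10=C1/oxirane/C4=C5 segment should secure this), 1,2- rather than 1,4-addition to the enal (normal for allylchromium), and reduction of the allylic bromide only (Cr(II) is too weak a reductant for the oxirane and enoates).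

**Compound list**
1 | but-2-yn-1-ol | CC#CCO | starting material
2 | sodium cyclic (Z)-alkenylalanate (2,2-bis(2-methoxyethoxy)-3-methyl-2,5-dihydro-1,2-oxaluminol-2-uide) | CC1=CCO[Al-]1(OCCOC)OCCOC.[Na+] | intermediate
3 | (2Z)-3-iodobut-2-en-1-ol | C/C(I)=C/CO | intermediate
4 | tert-butyl{[(2Z)-3-iodobut-2-en-1-yl]oxy}dimethylsilane | C/C(I)=C/CO[Si](C)(C)C(C)(C)C | intermediate
5 | prop-2-yn-1-ol | C#CCO | starting material
6 | (4Z)-6-[(tert-butyldimethylsilyl)oxy]-4-methylhex-4-en-2-yn-1-ol | OCC#C/C(C)=C\CO[Si](C)(C)C(C)(C)C | intermediate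
7 | (2Z,4Z)-6-[(tert-butyldimethylsilyl)oxy]-4-methylhexa-2,4-dien-1-ol | OC/C=C\C(\C)=C/CO[Si](C)(C)C(C)(C)C | intermediate
8 | [(2R,3S)-3-{(2Z)-4-[(tert-butyldimethylsilyl)oxy]but-2-en-2-yl}oxiran-2-yl]methanol | OC[C@H]1O[C@H]1/C(C)=C\CO[Si](C)(C)C(C)(C)C | intermediate
9 | (2S,3S)-3-{(2Z)-4-[(tert-butyldimethylsilyl)oxy]but-2-en-2-yl}oxirane-2-carbaldehyde | O=C[C@H]1O[C@H]1/C(C)=C\CO[Si](C)(C)C(C)(C)C | intermediate
10 | methyl (triphenyl-λ5-phosphanylidene)acetate | COC(=O)C=P(c1ccccc1)(c1ccccc1)c1ccccc1 | starting material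
11 | methyl iodo(triphenyl-λ5-phosphanylidene)acetate | COC(=O)C(I)=P(c1ccccc1)(c1ccccc1)c1ccccc1 | intermediate
12 | methyl (2Z)-3-[(2R,3S)-3-{(2Z)-4-[(tert-butyldimethylsilyl)oxy]but-2-en-2-yl}oxiran-2-yl]-2-iodoprop-2-enoate | COC(=O)/C(I)=C/[C@H]1O[C@H]1/C(C)=C\CO[Si](C)(C)C(C)(C)C | intermediate
13 | benzyl (2E)-2-methylbut-2-enoate | C/C=C(\C)C(=O)OCc1ccccc1 | starting material
14 | benzyl (2S,3R)-2,3-dimethyloxirane-2-carboxylate | O=C(OCc1ccccc1)[C@@]1(C)O[C@@H]1C | intermediate
15 | benzyl (2S,3S)-3-acetoxy-2-hydroxy-2-methylbutanoate | O=C(OCc1ccccc1)[C@@](C)(O)[C@H](C)OC(C)=O | intermediate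
16 | benzyl (2S,3S)-3-acetoxy-2-methyl-2-[(triethylsilyl)oxy]butanoate | O=C(OCc1ccccc1)[C@@](C)(O[Si](CC)(CC)CC)[C@H](C)OC(C)=O | intermediate
17 | (2S,3S)-3-acetoxy-2-methyl-2-[(triethylsilyl)oxy]butanoic acid | OC(=O)[C@@](C)(O[Si](CC)(CC)CC)[C@H](C)OC(C)=O | intermediate
18 | [(4R)-2,2-dimethyl-1,3-dioxolan-4-yl]methanol | OC[C@@H]1COC(C)(C)O1 | starting material
19 | (4R)-4-{[(4-methoxybenzyl)oxy]methyl}-2,2-dimethyl-1,3-dioxolane | COc1ccc(COC[C@@H]2COC(C)(C)O2)cc1 | intermediate
20 | (2S)-3-[(4-methoxybenzyl)oxy]propane-1,2-diol | COc1ccc(COC[C@@H](O)CO)cc1 | intermediate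
21 | (2R)-1-[(4-methoxybenzyl)oxy]-3-[(triethylsilyl)oxy]propan-2-ol | COc1ccc(COC[C@@H](O)CO[Si](CC)(CC)CC)cc1 | intermediate
22 | (2R)-1-[(4-methoxybenzyl)oxy]-3-[(triethylsilyl)oxy]propan-2-yl (2S,3S)-3-acetoxy-2-methyl-2-[(triethylsilyl)oxy]butanoate | COc1ccc(COC[C@@H](OC(=O)[C@@](C)(O[Si](CC)(CC)CC)[C@H](C)OC(C)=O)CO[Si](CC)(CC)CC)cc1 | intermediate
23 | (2R)-1-[(4-methoxybenzyl)oxy]-3-oxopropan-2-yl (2S,3S)-3-acetoxy-2-methyl-2-[(triethylsilyl)oxy]butanoate | COc1ccc(COC[C@@H](OC(=O)[C@@](C)(O[Si](CC)(CC)CC)[C@H](C)OC(C)=O)C=O)cc1 | intermediate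
24 | methyl prop-2-ynoate | C#CC(=O)OC | starting material
25 | methyl 2-(diisobutylalumanyl)prop-2-enoate | C=C(C(=O)OC)[Al](CC(C)C)CC(C)C | intermediate
26 | methyl (4R)-3-hydroxy-5-[(4-methoxybenzyl)oxy]-2-methylidene-4-(R*CO-oxy)pentanoate, C3 epimers | C=C(C(=O)OC)C(O)[C@H](OC(=O)[C@@](C)(O[Si](CC)(CC)CC)[C@H](C)OC(C)=O)COCc1ccc(OC)cc1 | intermediate
27 | methyl (4R)-3-[(tert-butyldimethylsilyl)oxy]-5-[(4-methoxybenzyl)oxy]-2-methylidene-4-(R*CO-oxy)pentanoate, C3 epimers | C=C(C(=O)OC)C(O[Si](C)(C)C(C)(C)C)[C@H](OC(=O)[C@@](C)(O[Si](CC)(CC)CC)[C@H](C)OC(C)=O)COCc1ccc(OC)cc1 | intermediate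
28 | methyl (4R)-3-[(tert-butyldimethylsilyl)oxy]-5-hydroxy-2-methylidene-4-(R*CO-oxy)pentanoate, C3 epimers | C=C(C(=O)OC)C(O[Si](C)(C)C(C)(C)C)[C@H](OC(=O)[C@@](C)(O[Si](CC)(CC)CC)[C@H](C)OC(C)=O)CO | intermediate
29 | methyl (4S)-3-[(tert-butyldimethylsilyl)oxy]-2-methylidene-5-oxo-4-(R*CO-oxy)pentanoate, C3 epimers | C=C(C(=O)OC)C(O[Si](C)(C)C(C)(C)C)[C@H](OC(=O)[C@@](C)(O[Si](CC)(CC)CC)[C@H](C)OC(C)=O)C=O | intermediate
30 | seco C9 alcohol (C7–OTBS epimers, C8–OCOR*, C9–OH, C6–OTBS; 8R,9S,2R,3S; 1(10)E,4Z) | C=C(C(=O)OC)C(O[Si](C)(C)C(C)(C)C)[C@H](OC(=O)[C@@](C)(O[Si](CC)(CC)CC)[C@H](C)OC(C)=O)[C@@H](O)/C(C(=O)OC)=C\[C@H]1O[C@H]1/C(C)=C\CO[Si](C)(C)C(C)(C)C | intermediate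
31 | seco C9 tiglate (as 30, C9–O-tigloyl) | C=C(C(=O)OC)C(O[Si](C)(C)C(C)(C)C)[C@H](OC(=O)[C@@](C)(O[Si](CC)(CC)CC)[C@H](C)OC(C)=O)[C@@H](OC(=O)/C(C)=C/C)/C(C(=O)OC)=C\[C@H]1O[C@H]1/C(C)=C\CO[Si](C)(C)C(C)(C)C | intermediate
32 | seco triol (C6–OH, C7–OH epimers, tertiary OH; C8–OCOR, C9–OTig) | C=C(C(=O)OC)C(O)[C@H](OC(=O)[C@@](C)(O)[C@H](C)OC(C)=O)[C@@H](OC(=O)/C(C)=C/C)/C(C(=O)OC)=C\[C@H]1O[C@H]1/C(C)=C\CO | intermediate
33 | seco enal (C6 aldehyde, 4Z; C7–OH epimers) | C=C(C(=O)OC)C(O)[C@H](OC(=O)[C@@](C)(O)[C@H](C)OC(C)=O)[C@@H](OC(=O)/C(C)=C/C)/C(C(=O)OC)=C\[C@H]1O[C@H]1/C(C)=C\C=O | intermediate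
34 | seco bromo-aldehyde (C13–Br, 7Z; C6 aldehyde) | BrC/C(C(=O)OC)=C\[C@H](OC(=O)[C@@](C)(O)[C@H](C)OC(C)=O)[C@@H](OC(=O)/C(C)=C/C)/C(C(=O)OC)=C\[C@H]1O[C@H]1/C(C)=C\C=O | intermediate
35 | allylchromium(III) species (C13–CrCl2, solvent ligands omitted) | Cl[Cr](Cl)C/C(C(=O)OC)=C\[C@H](OC(=O)[C@@](C)(O)[C@H](C)OC(C)=O)[C@@H](OC(=O)/C(C)=C/C)/C(C(=O)OC)=C\[C@H]1O[C@H]1/C(C)=C\C=O | intermediate
36 | seco hydroxy ester (ten-membered ring closed, 6R-OH, 7R; C12 methyl ester), formed as its chromium alkoxide | C=C(C(=O)OC)[C@@H]1[C@H](O)/C=C(/C)[C@@H]2O[C@@H]2/C=C(/C(=O)OC)[C@H](OC(=O)/C(C)=C/C)[C@H]1OC(=O)[C@@](C)(O)[C@H](C)OC(C)=O | intermediate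
37 | CNP0202690.1 | C=C1C(=O)O[C@@H]2/C=C(/C)[C@@H]3O[C@@H]3/C=C(/C(=O)OC)[C@H](OC(=O)/C(C)=C/C)[C@@H](OC(=O)[C@@](C)(O)[C@H](C)OC(C)=O)[C@H]12 | target

**Totals**
Total step count: 26. Longest linear sequence: 16 steps (steps 8–11, 15–26).

**Steps most likely to fail**

1. Step 26. What may go wrong: oligomerisation instead of ring closure, 1,4-elimination of the C8 carboxylate from the allylchromium before it finds the aldehyde, or addition through the wrong face or transition-state geometry (trans-lactone or C7 epimer). Fallback, setting out from 26 and 12 and returning at 37: the C6–C7 bond is made first under acyclic control and the ring is closed at C9–C10. 26 is converted with NBS/Me2S into the allylic bromide F1. 12 is desilylated with HF·pyridine to the allylic alcohol F2 and oxidised with MnO2 to the enal F3. Indium-mediated Barbier allylation of F3 with F1 in THF–water gives the syn hydroxy ester F4, which lactonises to the cis-α-methylene-γ-butyrolactone F5. DDQ removes the PMB group to give the alcohol F6, and Dess–Martin oxidation gives the aldehyde F7. An intramolecular Ni/Cr coupling of the alkenyl iodide with the C9 aldehyde at high dilution closes the ten-membered ring to the macrocyclic alcohol F8. Yamaguchi tigloylation gives the tiglate F9, and HF·pyridine removes the triethylsilyl group to give 37.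

2. Step 21. What may go wrong: poor facial selectivity at C9, because the catalyst has to override the Felkin–Anh preference of the α-acyloxy aldehyde, and partial δ-lactonisation of the C9 alkoxide. Fallback, setting out from 29 and 12 and returning at 30: ligand-free NiCl2/CrCl2 coupling is allowed to follow substrate control and should give mainly the 9R alcohol F10. Dess–Martin oxidation gives the cross-conjugated C9 ketone F11. Luche reduction (NaBH4, CeCl3, MeOH, −78 °C) delivers hydride 1,2 along the same Felkin–Anh trajectory, which now gives the 8,9-syn alcohol 30.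

3. Step 5. What may go wrong: slow and weakly enantioselective epoxidation, since Z-allylic alcohols with a branched alkenyl group at C3 are poor substrates for the titanium–tartrate catalyst, and Lewis-acid opening of the vinyl oxirane during a long reaction. Fallback, setting out from 7 and returning at 8: hydroxyl-directed VO(acac)2/t-BuOOH epoxidation (cis-specific, chemoselective for the allylic alcohol) gives the racemic cis-epoxy alcohol, that is 8 together with its enantiomer F12. Lipase-catalysed acetylation with vinyl acetate (kinetic resolution, enzyme chosen to acylate the unwanted antipode) converts F12 into the acetate F13 and leaves 8, which is separated and carried on.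

**Further compounds**
F1 | step 26 | methyl (2Z)-2-(bromomethyl)-5-[(4-methoxybenzyl)oxy]-4-(R*CO-oxy)pent-2-enoate | BrC/C(C(=O)OC)=C\[C@H](OC(=O)[C@@](C)(O[Si](CC)(CC)CC)[C@H](C)OC(C)=O)COCc1ccc(OC)cc1
F2 | step 26 | methyl (2Z)-3-[(2R,3S)-3-{(2Z)-4-hydroxybut-2-en-2-yl}oxiran-2-yl]-2-iodoprop-2-enoate | COC(=O)/C(I)=C/[C@H]1O[C@H]1/C(C)=C\CO
F3 | step 26 | methyl (2Z)-2-iodo-3-[(2R,3S)-3-{(2Z)-4-oxobut-2-en-2-yl}oxiran-2-yl]prop-2-enoate | COC(=O)/C(I)=C/[C@H]1O[C@H]1/C(C)=C\C=O
F4 | step 26 | syn hydroxy ester from F1 and F3 (C6–OH, C7–C11(=CH2)CO2Me; alkenyl iodide, PMB ether) | C=C(C(=O)OC)[C@H]([C@H](O)/C=C(/C)[C@@H]1O[C@@H]1/C=C(\I)C(=O)OC)[C@H](OC(=O)[C@@](C)(O[Si](CC)(CC)CC)[C@H](C)OC(C)=O)COCc1ccc(OC)cc1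
F5 | step 26 | cis-α-methylene-γ-butyrolactone (6R,7R) with C9–OPMB and C10 alkenyl iodide | C=C1C(=O)O[C@H](/C=C(/C)[C@@H]2O[C@@H]2/C=C(\I)C(=O)OC)[C@@H]1[C@H](OC(=O)[C@@](C)(O[Si](CC)(CC)CC)[C@H](C)OC(C)=O)COCc1ccc(OC)cc1
F6 | step 26 | lactone with free C9 primary alcohol | C=C1C(=O)O[C@H](/C=C(/C)[C@@H]2O[C@@H]2/C=C(\I)C(=O)OC)[C@@H]1[C@H](OC(=O)[C@@](C)(O[Si](CC)(CC)CC)[C@H](C)OC(C)=O)CO
F7 | step 26 | lactone C9 aldehyde | C=C1C(=O)O[C@H](/C=C(/C)[C@@H]2O[C@@H]2/C=C(\I)C(=O)OC)[C@@H]1[C@H](OC(=O)[C@@](C)(O[Si](CC)(CC)CC)[C@H](C)OC(C)=O)C=O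
F8 | step 26 | macrocyclic C9 alcohol (9S; side chain O-TES) | C=C1C(=O)O[C@@H]2/C=C(/C)[C@@H]3O[C@@H]3/C=C(/C(=O)OC)[C@H](O)[C@@H](OC(=O)[C@@](C)(O[Si](CC)(CC)CC)[C@H](C)OC(C)=O)[C@H]12
F9 | step 26 | O-triethylsilyl ether of 37 | C=C1C(=O)O[C@@H]2/C=C(/C)[C@@H]3O[C@@H]3/C=C(/C(=O)OC)[C@H](OC(=O)/C(C)=C/C)[C@@H](OC(=O)[C@@](C)(O[Si](CC)(CC)CC)[C@H](C)OC(C)=O)[C@H]12
F10 | step 21 | 9R epimer of 30 | C=C(C(=O)OC)C(O[Si](C)(C)C(C)(C)C)[C@H](OC(=O)[C@@](C)(O[Si](CC)(CC)CC)[C@H](C)OC(C)=O)[C@H](O)/C(C(=O)OC)=C\[C@H]1O[C@H]1/C(C)=C\CO[Si](C)(C)C(C)(C)C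
F11 | step 21 | C9 ketone of 30 | C=C(C(=O)OC)C(O[Si](C)(C)C(C)(C)C)[C@H](OC(=O)[C@@](C)(O[Si](CC)(CC)CC)[C@H](C)OC(C)=O)C(=O)/C(C(=O)OC)=C\[C@H]1O[C@H]1/C(C)=C\CO[Si](C)(C)C(C)(C)C
F12 | step 5 | [(2S,3R)-3-{(2Z)-4-[(tert-butyldimethylsilyl)oxy]but-2-en-2-yl}oxiran-2-yl]methanol (enantiomer of 8) | OC[C@@H]1O[C@@H]1/C(C)=C\CO[Si](C)(C)C(C)(C)C
F13 | step 5 | [(2S,3R)-3-{(2Z)-4-[(tert-butyldimethylsilyl)oxy]but-2-en-2-yl}oxiran-2-yl]methyl acetate | CC(=O)OC[C@@H]1O[C@@H]1/C(C)=C\CO[Si](C)(C)C(C)(C)C
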